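All runs are calculated with constants of no real substance; scatter was added.

1. Per 0.0250 M of extra second nucleophile, from the grey run to the teal run, mean other capture product rose from 30.7% to 42.1%, and mean target fell from 11.9% to 9.68%. The decision is whether the next flask gets 0.100 M of second nucleophile, with substrate and first nucleophile left as they were.

| flask | substrate | first nucleophile | second nucleophile | remark | time |
|---|---|---|---|---|---|
| grey | 0.10 M | 0.18 M | 0.050 M | run made earlier |  |
| teal | 0.10 M | 0.18 M | 0.075 M | run made earlier |  |
| flask | 0.10 M | 0.180 M | 0.100 M |  | 8.0 d |

- grey (time / d: other capture product / %, target / %): 0.417: 30.6, 12.1; 0.833: 30.4, 11.5; 2.08: 31.4, 12.7; 5.00: 30.4, 11.2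
- teal (time / d: other capture product / %, target / %): 1.25: 41.5, 10.5; 2.50: 43.2, 9.3; 4.00: 41.3, 9.8; 5.00: 42.5, 9.1

(standard deviation of a reading: 1 percentage point)

1. share of other capture product in other capture product plus target at 3.0 min
2. share of other capture product in other capture product plus target at 8.0 d

- amounts and yields of target count crystals too
- given per volume of solution although it is solid: crystals
- the analysis behind the earlier runs scatters by 1 percentage point, standard deviation
- what may be going on: intermediate -> solvolysis product; substrate -> intermediate; first nucleophile + intermediate -> target; second nucleophile + intermediate -> other capture product; target <-> isomer of the product; crystals <-> target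

2. Neither run drifts beyond its scatter of 1 percentage point, so we use the means and follow one intermediate molecule to its fork.

3. We call C the apparent crossover concentration: the [second nucleophile] at which that molecule is as likely to end as target, as read in these runs, as in other capture product. Target that has passed to isomer of the product is not in these readings, so C is a net-yield constant and may lie below the crossover at the fork itself; we use it at the 0.18 M of first nucleophile in these runs. Summed over the run, target as read equals C times ln(charge of second nucleophile over what is left). The grey run gives 12.5 mM and the teal run 11.7 mM, so we take 12.1 mM.

4. K is the [second nucleophile] at which capture by it has even chances against every other exit. The runs give 0.0728 M and 0.0702 M, so we take 0.0715 M. For the new flask we try 0.0500 M left: second nucleophile used plus K times the logarithm comes to 0.0996 M, which matches the 0.10 M of substrate.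

5. Our reckoning for the new flask is then target 8.39% and a final share of 85.6%. Taking the charge as still present at 3.0 min, and applying this net-yield C that early, which is the weak point, we get an early share of 89.2%. We accept that loss of target and charge 0.100 M.

6. The forecast says 89% and 85.5%, and warns that “the runs do not show early behaviour”.

The flask gives 86.6% at 3.0 min and 85.6% at 8.0 d.

    intermediate → solvolysis product (k = 2900 /h)
    substrate → intermediate (k = 0.410 /h)
    first nucleophile + intermediate → target (k = 4300 /M/h)
    second nucleophile + intermediate → other capture product (k = 50000 /M/h)
    target ⇌ isomer of the product (K = 0.580, k = 0.290 /h)
    crystals ⇌ target, rate k6*(cs6 - [target]) while solid is left; crystals form when [target] > cs6 (solubility = 3.40 mM, k = 120 /h)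

With the 50.3% of its second nucleophile left in the flask after 8.00 d, C gives 8.31% target, where the flask holds 8.37% beside 1.97% isomer of the product; the crossover at the fork itself, from the constants, is 15.5 mM. The neighbouring flask with 0.25 M of substrate keeps 10.8% of its second nucleophile and holds 35.7% other capture product. There C gives 10.8% target and a share of 76.8%, where that flask holds 11.8% target and ends at a share of 75.2%.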